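**Plan**

- Cuts: (a) the C2–C3 bond of quinone ring B; (b) the aryl C7–CH2 bond; (c) the C–vinyl and C–CH3 bonds at the E-trisubstituted olefin; (d) the propargylic C–C bond and the tertiary C–O bond.
- Enabling feature: C2 and C3 are the α-carbons of C1=O and C4=O, which sit on the adjacent carbons C8a and C4a of benzene ring A. Two ortho enol ethers can therefore be joined at their β-carbons by oxidation, and the 2,3-dihydro-1,4-dione formed is the keto tautomer of the hydroquinone, so the same oxidant carries it to the quinone.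
- Forward: ring B is closed on a chloroarene (steps 1–4), the quinone is masked as its dimethyl ether (step 5), the chain is built from geraniol (steps 6–10), the parts are joined by B-alkyl Suzuki–Miyaura coupling (step 11), then acetylation and oxidative unmasking follow (steps 12–13).
- Stereochemistry: Sharpless asymmetric epoxidation of geraniol sets both centres (secondary centre kept, tertiary centre inverted by anti hydration). Syn carboalumination sets the E olefin. The 2-methyl/7-chain pattern is fixed by which ortho carbon of ring A carries which enol ether.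

Key step: step 4

Assumption: 1-(5-chloro-2-hydroxyphenyl)propan-1-one is taken as a purchasable compound (it is the Fries rearrangement product of 4-chlorophenyl propanoate).

**Route**

Step 1
Reactants: 1 1-(5-chloro-2-hydroxyphenyl)propan-1-one
Product: 2 4-chloro-2-propanoylphenyl trifluoromethanesulfonate
Conditions: Tf2O (1.2 equiv), pyridine, CH2Cl2, 0 °C
Reagents that add atoms: trifluoromethanesulfonic anhydride, O=S(=O)(OS(=O)(=O)C(F)(F)F)C(F)(F)F
Why: O-sulfonylation of the phenol turns the future C4a into a cross-coupling site while the ketone and the aryl chloride stay inert.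

Step 2
Reactants: 2 4-chloro-2-propanoylphenyl trifluoromethanesulfonate; 3 tributyl(1-ethoxyethenyl)stannane
Product: 4 1-[5-chloro-2-(1-ethoxyethenyl)phenyl]propan-1-one
Conditions: 3 (1.1 equiv), PdCl2(PPh3)2 (5 mol %), LiCl (3 equiv), 1,4-dioxane, 90 °C; aqueous KF work-up; chromatography on Et3N-treated silica
Reagents that add atoms: none
Why: Stille coupling, in which zerovalent palladium inserts into the C–OTf bond activated by the ortho ketone far faster than into the C–Cl bond, so the future C4 and C3 arrive already at the enol ether level and are kept by the neutral work-up.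

Step 3
Reactants: 4 1-[5-chloro-2-(1-ethoxyethenyl)phenyl]propan-1-one
Product: 6 tert-butyl({(1Z)-1-[5-chloro-2-(1-ethoxyethenyl)phenyl]prop-1-en-1-yl}oxy)dimethylsilane, via potassium enolate 5 (not isolated)
Conditions: KN(SiMe3)2 (1.1 equiv), THF, −78 °C; TBSCl (1.2 equiv), −78 °C → 0 °C; non-aqueous work-up (pentane, filtration)
Reagents that add atoms: tert-butyldimethylsilyl chloride, CC(C)(C)[Si](C)(C)Cl
Why: Kinetic deprotonation of the only enolisable position and O-silylation of the enolate should give the mixed bis(enol ether); no second carbonyl group is present, so no aldol pathway competes, and the enol ether geometry is of no consequence for step 4.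

Step 4
Reactants: 6 tert-butyl({(1Z)-1-[5-chloro-2-(1-ethoxyethenyl)phenyl]prop-1-en-1-yl}oxy)dimethylsilane
Product: 8 7-chloro-2-methylnaphthalene-1,4-dione, via 7-chloro-4-ethoxy-2-methylnaphthalen-1-ol 7 (not isolated)
Conditions: (NH4)2Ce(NO3)6 (4.5 equiv), NaHCO3 (9 equiv), MeCN (0.02 M), −30 °C → 0 °C; then H2O, 0 °C
Reagents that add atoms: water, O
Why: Proposed new method: one-electron oxidation of the silyl enol ether of 6 by tetravalent cerium should give a radical cation whose β-carbon (future C2) is electrophilic and is attacked by the nucleophilic CH2 terminus (future C3) of the ortho 1-ethoxyethenyl group; a second electron transfer with loss of the silyl group and a proton should give the aromatic ethoxynaphthol 7, which two further equivalents of oxidant and water should convert into quinone 8 with loss of ethanol. The closest known reaction type is the oxidative coupling, by (NH4)2Ce(NO3)6 or at an anode, of a silyl enol ether with an enol ether or a second silyl enol ether to a 1,4-dicarbonyl compound, known both between two molecules and within one molecule; here the tether is benzene ring A and the 1,4-dione formed is the keto tautomer of a hydroquinone. Ring B closes in the 6-endo-trig mode with respect to the attacked ethoxyethenyl double bond, the only mode that places the developing positive charge on the oxygen-bearing benzylic carbon. No stereocentre is formed. The step needs ring closure to outrun desilylation, capture of the radical cation by nitrate and coupling between two molecules, which the ortho placement of the two enol ethers (six-membered transition state), high dilution, low temperature and the NaHCO3 buffer should secure; the position of the methyl group relative to chlorine cannot vary because C1 and C4 are already bonded to C8a and C4a.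

Step 5
Reactants: 8 7-chloro-2-methylnaphthalene-1,4-dione
Product: 10 7-chloro-1,4-dimethoxy-2-methylnaphthalene, via 7-chloro-2-methylnaphthalene-1,4-diol 9 (not isolated)
Conditions: Na2S2O4, Bu4NBr (cat.), THF/H2O, rt; then KOH (aq), Me2SO4, rt, under N2
Reagents that add atoms: dimethyl sulfate, COS(=O)(=O)OC
Why: Dithionite reduction to the hydroquinone and Williamson O-methylation is the standard way to mask a 2-methylnaphthoquinone for organometallic chemistry, and the aryl chloride is inert.

Step 6
Reactants: 11 geraniol, (2E)-3,7-dimethylocta-2,6-dien-1-ol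
Product: 12 [(2R,3R)-3-methyl-3-(4-methylpent-3-en-1-yl)oxiran-2-yl]methanol
Conditions: Ti(OiPr)4 (5 mol %), D-(−)-diethyl tartrate (7 mol %), t-BuOOH (1.5 equiv), 4 Å molecular sieves, CH2Cl2, −20 °C
Reagents that add atoms: tert-butyl hydroperoxide, CC(C)(C)OO
Why: Sharpless asymmetric epoxidation, in which the allylic alcohol binds to the titanium tartrate catalyst so that only the 2,3-double bond is epoxidised and the D-(−)-tartrate directs oxygen to the face that gives the (2R,3R)-epoxide, setting both stereocentres.

Step 7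
Reactants: 12 [(2R,3R)-3-methyl-3-(4-methylpent-3-en-1-yl)oxiran-2-yl]methanol
Product: 13 [(2R,3R)-3-methyl-3-(4-methylpent-3-en-1-yl)oxiran-2-yl]methyl 4-methylbenzenesulfonate
Conditions: TsCl, Et3N, DMAP (cat.), CH2Cl2, 0 °C
Reagents that add atoms: 4-methylbenzenesulfonyl chloride, Cc1ccc(cc1)S(=O)(=O)Cl
Why: Sulfonylation of the primary alcohol under basic conditions leaves the trisubstituted epoxide and both stereocentres untouched.

Step 8
Reactants: 13 [(2R,3R)-3-methyl-3-(4-methylpent-3-en-1-yl)oxiran-2-yl]methyl 4-methylbenzenesulfonate; 14 trimethyl(prop-1-yn-1-yl)silane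
Product: 16 (2R,3R)-2-(but-3-yn-1-yl)-3-methyl-3-(4-methylpent-3-en-1-yl)oxirane, via silylalkyne 15 (not isolated)
Conditions: 14 (1.5 equiv), n-BuLi, THF, −78 °C → −20 °C; 13, −78 °C → 0 °C; then K2CO3, MeOH, rt
Reagents that add atoms: none
Why: SN2 alkylation of the primary tosylate by 3-lithio-1-(trimethylsilyl)propyne, a propargyl anion equivalent that reacts at its CH2 terminus, followed by methanolysis of the C–Si bond; the hindered epoxide is not opened by the organolithium without a Lewis acid.

Step 9
Reactants: 16 (2R,3R)-2-(but-3-yn-1-yl)-3-methyl-3-(4-methylpent-3-en-1-yl)oxirane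
Product: 17 (5R,6S)-6,10-dimethylundec-9-en-1-yne-5,6-diol
Conditions: HClO4 (3% aq), THF, 0 °C → rt
Reagents that add atoms: water, O
Why: Acid-catalysed anti hydration of a trisubstituted epoxide, in which water attacks the protonated epoxide at the tertiary carbon from the side opposite the C–O bond, so the tertiary centre is inverted (R to S) while the secondary centre keeps its configuration.

Step 10
Reactants: 17 (5R,6S)-6,10-dimethylundec-9-en-1-yne-5,6-diol; 18 bromoethene
Product: 20 (6S,7R,10E)-2,6,10-trimethyltrideca-2,10,12-triene-6,7-diol, via alkenylalane 19 (not isolated)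
Conditions: AlMe3 (5 equiv), Cp2ZrCl2 (0.5 equiv), CH2Cl2, 0 °C → rt; then 18 (excess), Pd(PPh3)4 (5 mol %), ZnCl2, THF, rt; aqueous potassium sodium tartrate work-up
Reagents that add atoms: trimethylaluminium, C[Al](C)C
Why: Negishi zirconium-catalysed carboalumination adds methyl and aluminium syn across the terminal alkyne with aluminium on the terminal carbon (the hydroxyl groups ride along as aluminium alkoxides), and palladium-catalysed coupling of the alkenylalane with bromoethene proceeds with retention, fixing the E double bond.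

Step 11
Reactants: 20 (6S,7R,10E)-2,6,10-trimethyltrideca-2,10,12-triene-6,7-diol; 21 9-borabicyclo[3.3.1]nonane; 10 7-chloro-1,4-dimethoxy-2-methylnaphthalene
Product: 23 (6S,7R,10E)-13-(5,8-dimethoxy-7-methylnaphthalen-2-yl)-2,6,10-trimethyltrideca-2,10-diene-6,7-diol, via alkylborane 22 (not isolated)
Conditions: 21 (3 equiv), THF, 0 °C → rt; then 10, Pd(OAc)2 (5 mol %), 2-dicyclohexylphosphino-2′,6′-dimethoxybiphenyl (10 mol %), K3PO4 (3 M aq), 65 °C
Reagents that add atoms: none
Why: The borane should add only to the unhindered terminal vinyl group of the diene with boron on the terminal carbon, and B-alkyl Suzuki–Miyaura coupling with the aryl chloride, enabled by the electron-rich biaryl phosphine, should form the C7–CH2 bond without touching olefin geometry or stereocentres.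

Step 12
Reactants: 23 (6S,7R,10E)-13-(5,8-dimethoxy-7-methylnaphthalen-2-yl)-2,6,10-trimethyltrideca-2,10-diene-6,7-diol
Product: 24 (6S,7R,10E)-13-(5,8-dimethoxy-7-methylnaphthalen-2-yl)-6-hydroxy-2,6,10-trimethyltrideca-2,10-dien-7-yl acetate
Conditions: Ac2O, pyridine, DMAP (cat.), CH2Cl2, 0 °C → rt
Reagents that add atoms: acetic anhydride, CC(=O)OC(C)=O
Why: Acylation discriminates the secondary hydroxyl group from the hindered tertiary one, so only the oxygen on C7 should be acetylated.

Step 13
Reactants: 24 (6S,7R,10E)-13-(5,8-dimethoxy-7-methylnaphthalen-2-yl)-6-hydroxy-2,6,10-trimethyltrideca-2,10-dien-7-yl acetate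
Product: 25 chabrolonaphthoquinone B, (6S,7R,10E)-6-hydroxy-2,6,10-trimethyl-13-(7-methyl-5,8-dioxo-5,8-dihydronaphthalen-2-yl)trideca-2,10-dien-7-yl acetate
Conditions: (NH4)2Ce(NO3)6 (2.5 equiv), MeCN/H2O (2:1), 0 °C
Reagents that add atoms: water, O
Why: Oxidative demethylation of the 1,4-dimethoxynaphthalene by tetravalent cerium (two one-electron oxidations, addition of water, loss of methanol) should release the quinone, while the acetate, the tertiary alcohol and the isolated trisubstituted double bonds are not oxidised under these conditions.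

**Compound list**

1 | 1-(5-chloro-2-hydroxyphenyl)propan-1-one | CCC(=O)c1cc(Cl)ccc1O | starting material
2 | 4-chloro-2-propanoylphenyl trifluoromethanesulfonate | CCC(=O)c1cc(Cl)ccc1OS(=O)(=O)C(F)(F)F | intermediate
3 | tributyl(1-ethoxyethenyl)stannane | CCCC[Sn](CCCC)(CCCC)C(=C)OCC | starting material
4 | 1-[5-chloro-2-(1-ethoxyethenyl)phenyl]propan-1-one | CCOC(=C)c1ccc(Cl)cc1C(=O)CC | intermediate
5 | potassium (1Z)-1-[5-chloro-2-(1-ethoxyethenyl)phenyl]prop-1-en-1-olate | CCOC(=C)c1ccc(Cl)cc1/C([O-])=C/C.[K+] | intermediate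
6 | tert-butyl({(1Z)-1-[5-chloro-2-(1-ethoxyethenyl)phenyl]prop-1-en-1-yl}oxy)dimethylsilane | CCOC(=C)c1ccc(Cl)cc1/C(O[Si](C)(C)C(C)(C)C)=C/C | intermediate
7 | 7-chloro-4-ethoxy-2-methylnaphthalen-1-ol | CCOc1cc(C)c(O)c2cc(Cl)ccc12 | intermediate
8 | 7-chloro-2-methylnaphthalene-1,4-dione | CC1=CC(=O)c2ccc(Cl)cc2C1=O | intermediate
9 | 7-chloro-2-methylnaphthalene-1,4-diol | Cc1cc(O)c2ccc(Cl)cc2c1O | intermediate
10 | 7-chloro-1,4-dimethoxy-2-methylnaphthalene | COc1cc(C)c(OC)c2cc(Cl)ccc12 | intermediate
11 | geraniol, (2E)-3,7-dimethylocta-2,6-dien-1-ol | CC(C)=CCC/C(C)=C/CO | starting material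
12 | [(2R,3R)-3-methyl-3-(4-methylpent-3-en-1-yl)oxiran-2-yl]methanol | OC[C@H]1O[C@]1(C)CCC=C(C)C | intermediate
13 | [(2R,3R)-3-methyl-3-(4-methylpent-3-en-1-yl)oxiran-2-yl]methyl 4-methylbenzenesulfonate | Cc1ccc(cc1)S(=O)(=O)OC[C@H]1O[C@]1(C)CCC=C(C)C | intermediate
14 | trimethyl(prop-1-yn-1-yl)silane | CC#C[Si](C)(C)C | starting material
15 | {4-[(2R,3R)-3-methyl-3-(4-methylpent-3-en-1-yl)oxiran-2-yl]but-1-yn-1-yl}trimethylsilane | C[Si](C)(C)C#CCC[C@H]1O[C@]1(C)CCC=C(C)C | intermediate
16 | (2R,3R)-2-(but-3-yn-1-yl)-3-methyl-3-(4-methylpent-3-en-1-yl)oxirane | C#CCC[C@H]1O[C@]1(C)CCC=C(C)C | intermediate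
17 | (5R,6S)-6,10-dimethylundec-9-en-1-yne-5,6-diol | O[C@H](CCC#C)[C@@](C)(O)CCC=C(C)C | intermediate
18 | bromoethene | C=CBr | starting material
19 | [(1E,5R,6S)-5,6-bis(dimethylalumanyloxy)-2,6,10-trimethylundeca-1,9-dien-1-yl]dimethylalumane | C[Al](C)/C=C(\C)CC[C@@H](O[Al](C)C)[C@@](C)(O[Al](C)C)CCC=C(C)C | intermediate
20 | (6S,7R,10E)-2,6,10-trimethyltrideca-2,10,12-triene-6,7-diol | O[C@H](CC/C(C)=C/C=C)[C@@](C)(O)CCC=C(C)C | intermediate
21 | 9-borabicyclo[3.3.1]nonane | B1C2CCCC1CCC2 | starting material
22 | (6S,7R,10E)-13-(9-borabicyclo[3.3.1]nonan-9-yl)-2,6,10-trimethyltrideca-2,10-diene-6,7-diol | O[C@H](CC/C(C)=C/CCB1C2CCCC1CCC2)[C@@](C)(O)CCC=C(C)C | intermediate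
23 | (6S,7R,10E)-13-(5,8-dimethoxy-7-methylnaphthalen-2-yl)-2,6,10-trimethyltrideca-2,10-diene-6,7-diol | O[C@H](CC/C(C)=C/CCc1ccc2c(OC)cc(C)c(OC)c2c1)[C@@](C)(O)CCC=C(C)C | intermediate
24 | (6S,7R,10E)-13-(5,8-dimethoxy-7-methylnaphthalen-2-yl)-6-hydroxy-2,6,10-trimethyltrideca-2,10-dien-7-yl acetate | CC(=O)O[C@H](CC/C(C)=C/CCc1ccc2c(OC)cc(C)c(OC)c2c1)[C@@](C)(O)CCC=C(C)C | intermediate
25 | chabrolonaphthoquinone B | CC(=O)O[C@H](CC/C(C)=C/CCc1ccc2c(c1)C(=O)C(C)=CC2=O)[C@@](C)(O)CCC=C(C)C | target

**Totals and risks**

Total step count: 13. Longest linear sequence: 8 steps (steps 1–5 then 11–13, or steps 6–10 then 11–13).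

Steps most likely to fail:

1. Step 4 (proposed new method). The silyl or ethyl enol ether may be hydrolysed before electron transfer, or the radical cation may be captured by nitrate or by a second molecule before the ring closes. The fallback uses known chemistry, sets out from 4 and comes back at 8. Bromination of the enol ether of 4 with NBS in THF/H2O at 0 °C should give 2-bromo-1-(4-chloro-2-propanoylphenyl)ethan-1-one F1. Kornblum oxidation (DMSO, NaHCO3, warm) should give 2-(4-chloro-2-propanoylphenyl)-2-oxoacetaldehyde F2. Piperidinium acetate should then induce intramolecular aldol addition of the propanoyl α-carbon to the aldehyde, giving 7-chloro-3-hydroxy-2-methyl-2,3-dihydronaphthalene-1,4-dione F3, whose dehydration delivers 8 at the quinone oxidation level without an oxidant. The same C2–C3 bond is thus made by a polar aldol condensation instead of an oxidative coupling.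

2. Step 9. Partial ionisation to the tertiary cation (loss of inversion) or attack of water at the secondary carbon would erode diastereomeric or enantiomeric purity, and the acid may induce cyclisation of the new tertiary alcohol onto the terminal double bond. The fallback sets out from 11 and comes back at 17; it replaces intermolecular hydration by an intramolecular, stereospecific inversion at the secondary carbon. Sharpless asymmetric epoxidation of 11 with L-(+)-diethyl tartrate should give [(2S,3S)-3-methyl-3-(4-methylpent-3-en-1-yl)oxiran-2-yl]methanol F4. Thiophenol and aqueous NaOH in t-BuOH (Payne rearrangement with trapping of the terminal epoxide at C1) should give (2S,3S)-3,7-dimethyl-1-(phenylsulfanyl)oct-6-ene-2,3-diol F5. S-Methylation with Me3OBF4 should give [(2S,3S)-2,3-dihydroxy-3,7-dimethyloct-6-en-1-yl](methyl)phenylsulfanium tetrafluoroborate F6, which NaH should close to (2S)-6-methyl-2-[(2R)-oxiran-2-yl]hept-5-en-2-ol F7. Opening of F7 at its CH2 carbon with lithiated 14 should give (5R,6S)-6,10-dimethyl-1-(trimethylsilyl)undec-9-en-1-yne-5,6-diol F8, and K2CO3 in MeOH should give 17.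

3. Step 11. Hydroboration of the conjugated diene may not stop cleanly at the terminal carbon, the free hydroxyl groups may consume borane, and oxidative addition to the electron-rich aryl chloride may be slow enough for protodeboronation to compete. The fallback sets out from 17 and 10 and comes back at 23; it exchanges the roles of the partners. Carboalumination of 17 as in step 10 followed by I2 should give (1E,5R,6S)-1-iodo-2,6,10-trimethylundeca-1,9-diene-5,6-diol F9. Suzuki–Miyaura vinylation of 10 with potassium vinyltrifluoroborate (Pd(OAc)2, the same biaryl phosphine, K2CO3, THF/H2O, 80 °C) should give 7-ethenyl-1,4-dimethoxy-2-methylnaphthalene F10. Hydroboration of F10 with 21 should give 9-[2-(5,8-dimethoxy-7-methylnaphthalen-2-yl)ethyl]-9-borabicyclo[3.3.1]nonane F11, and coupling of F11 with F9 (PdCl2(dppf), AsPh3, Cs2CO3, DMF/THF/H2O, rt) should give 23.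

**Further compounds**

F1 | step 4 | 2-bromo-1-(4-chloro-2-propanoylphenyl)ethan-1-one | CCC(=O)c1cc(Cl)ccc1C(=O)CBr
F2 | step 4 | 2-(4-chloro-2-propanoylphenyl)-2-oxoacetaldehyde | CCC(=O)c1cc(Cl)ccc1C(=O)C=O
F3 | step 4 | 7-chloro-3-hydroxy-2-methyl-2,3-dihydronaphthalene-1,4-dione (mixture of diastereomers) | CC1C(O)C(=O)c2ccc(Cl)cc2C1=O
F4 | step 9 | [(2S,3S)-3-methyl-3-(4-methylpent-3-en-1-yl)oxiran-2-yl]methanol | OC[C@@H]1O[C@@]1(C)CCC=C(C)C
F5 | step 9 | (2S,3S)-3,7-dimethyl-1-(phenylsulfanyl)oct-6-ene-2,3-diol | O[C@H](CSc1ccccc1)[C@@](C)(O)CCC=C(C)C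
F6 | step 9 | [(2S,3S)-2,3-dihydroxy-3,7-dimethyloct-6-en-1-yl](methyl)phenylsulfanium tetrafluoroborate | C[S+](C[C@@H](O)[C@@](C)(O)CCC=C(C)C)c1ccccc1.F[B-](F)(F)F
F7 | step 9 | (2S)-6-methyl-2-[(2R)-oxiran-2-yl]hept-5-en-2-ol | C1[C@@H](O1)[C@@](C)(O)CCC=C(C)C
F8 | step 9 | (5R,6S)-6,10-dimethyl-1-(trimethylsilyl)undec-9-en-1-yne-5,6-diol | O[C@H](CCC#C[Si](C)(C)C)[C@@](C)(O)CCC=C(C)C
F9 | step 11 | (1E,5R,6S)-1-iodo-2,6,10-trimethylundeca-1,9-diene-5,6-diol | O[C@H](CC/C(C)=C/I)[C@@](C)(O)CCC=C(C)C
F10 | step 11 | 7-ethenyl-1,4-dimethoxy-2-methylnaphthalene | COc1cc(C)c(OC)c2cc(C=C)ccc12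
F11 | step 11 | 9-[2-(5,8-dimethoxy-7-methylnaphthalen-2-yl)ethyl]-9-borabicyclo[3.3.1]nonane | COc1cc(C)c(OC)c2cc(CCB3C4CCCC3CCC4)ccc12
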